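The data stem from a simulated flask for substances that don't exist, noise included.

Watch Q. It is charged at 0.190 M against 0.20 M of E, which makes it the limiting reagent, and its balance reads c(Q) + c(Z) + c(X) = 0.190 M. Z holds Q on loan; X holds it for good.

| flask | E | Q | temperature | remark | time |
|---|---|---|---|---|---|
| alpha | 0.13 M | 0.19 M | 28 °C | run made earlier |  |
| beta | 0.30 M | 0.19 M | 44 °C | run made earlier |  |
| south | 0.20 M | 0.190 M | 50 °C |  | 80 min |
| north-east | 0.20 M | 0.190 M |  | at 20 °C until 40 min, from then on at 50 °C | 80 min |
| south-east | 0.20 M | 0.190 M | 35 °C |  | 80 min |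
| north-west | 0.20 M | 0.190 M | 20 °C |  | 80 min |

| run | time / min | Z / % | E / % |
|---|---|---|---|
| alpha | 40.0 | 41.8 | 57.4 |
| alpha | 80.0 | 45.3 | 55.1 |
| alpha | 150 | 39.0 | 60.6 |
| alpha | 180 | 36.6 | 63.9 |
| alpha | 240 | 31.3 | 67.3 |
| beta | 6.00 | 19.8 | 81.2 |
| beta | 12.0 | 21.4 | 77.6 |
| beta | 25.0 | 18.5 | 81.3 |
| beta | 40.0 | 13.0 | 85.6 |
| beta | 80.0 | 6.6 | 93.4 |

(readings scatter by 1 percentage point)

- the flask that comes out highest in amount of Z, in percent of the E charged, or "all alike" when all lie within 1.5 percentage points (south / north-east / south-east / north-west / all alike)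
- Z at the end, in percent of the E charged, south
- Z at the end, in percent of the E charged, north-east
- Z at the end, in percent of the E charged, south-east
- Z at the end, in percent of the E charged, north-west

- what may be going on: Q -> X; E + Q <-> Z

Near equilibrium c(Z)/c(E) = K·c(Q), so the late fall of Z/E reads the fall of free Q. Alpha shows 0.00361 /min and beta 0.0191 /min. Stepping on geometrically with temperature gives 0.0357 /min at 50 °C, our burn rate of Q. It reads low, since Z hands Q back as it goes. At 20 °C the same step gives 0.00157 /min.

Now we bracket south. If every Q surviving this burn for 80 min sat in Z, Z would be 5.46 %: a first ceiling. But Z must stand in equilibrium with free Q. The peak readings, with X ignored, give K of 2.19 /M in beta and 6.27 /M in alpha, hence 1.48 /M at 50 °C. With E close to its charge, the ceiling tightens to 1.62 %, a soft one, as these K are read low. Burning Q at twice the rate gives the floor, 0.0930 %. The K we read is larger in the colder run and the burn is slower there, so we commit to north-west as the highest flask, with its forward speed unchecked.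

The forecast puts south at 1.2 %, inside our bracket, north-east at 5.5 %, south-east at 27 % and north-west at 45 %, the highest: “The cold flask is slow but keeps its Q”.

The flasks give 0.769 % in south, 4.75 % in north-east, 25.8 % in south-east and 43.9 % in north-west, so north-west comes out highest.

    Q → X (k = 5.10 × 10⁻⁵ /s, Ea = 84.0 kJ/mol)
    E + Q ⇌ Z (K = 21.0 /M, k = 0.00130 /M/s, Ea = 50.0 kJ/mol, ΔH = −56.0 kJ/mol)
    (constants at 20 °C)

South keeps 1.3 % of its Q, a burn at 1.52 times our rate, between the two fences. Taking away the backward run from Z to E + Q lifts south from 0.769 % to 48.1 %, the largest single effect but not the main reason; taking away the path from Q to X gives 25.7 %. A flask like south with 0.11 M of Q tests the rate: it is a share per minute, so the same share of Q should remain, and Z should scale with the charge to 0.445 %. That flask gives 1.3 % of its Q and 0.464 % of Z.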